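Leave the acid alone. The north-east flask is the one asked about, and these are the charges and readings so far:

| setting | north-east | south | flask |
|---|---|---|---|
| substrate | 0.050 M | 0.050 M | 0.050 M |
| acid | 0.050 mM | 0.034 mM | 0.0500 mM |
| remark | the very flask that is asked about, followed so far | run made earlier |  |
| time |  |  | 12 min |

| run | time / min | substrate / % | product / % |
|---|---|---|---|
| north-east | 0.500 | 94.6 | 4.9 |
| north-east | 1.00 | 90.9 | 8.4 |
| north-east | 1.33 | 87.6 | 12.1 |
| north-east | 2.00 | 82.3 | 17.4 |
| north-east | 2.50 | 79.0 | 21.6 |
| south | 1.00 | 93.9 | 6.9 |
| south | 2.00 | 86.9 | 12.5 |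
| south | 3.00 | 81.0 | 18.8 |
| south | 6.00 | 66.2 | 33.1 |
| south | 12.0 | 43.6 | 56.4 |

(readings scatter by 0.5 percentage points)

1. part of the substrate that has reacted at 12 min
2. pH of the solution at 12 min

- acid is the free proton; pH is minus the decimal logarithm of its molar concentration

I carry one quantity through the two runs, each read at its last point:

north-east: ln(charged/left) / (t · c(acid)) = 1.89 /mM/min
south: ln(charged/left) / (t · c(acid)) = 2.03 /mM/min
κ, the fall of ln c(substrate) per minute and per mM of acid, as the mean of these readings = 1.96 /mM/min

Multiplied by c(acid), κ gives the pseudo-first-order constant k. With c(acid) held steady, the lost part grows early as k·t, c(substrate) sinks late towards zero, and the exponential joins both ends. The south run stays on an exponential of its own out to 12.0 min.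

k = κ · c(acid) = 0.0980 /min
reacted at 12 min = 1 − exp(−k·t) = 69.2%

So I expect 30.8% substrate in the north-east flask when you come, the rest product. The forecast says 68.4% (66% to 70.5%), a little lower than mine, and pH 4.3 (4.26 to 4.36), on a rate that “fits acid acting as a catalyst that is not consumed”. I take its pH.

The flask gives 69.5% and pH 4.28; reckoned on the acid as charged, its 69.5% returns κ as 1.98 /mM/min. For the neighbour charged with 3.0 × 10⁻⁵ M of acid, κ on that charge gives 50.6% at 12 min; the neighbour reaches 52.5%.

    weak acid ⇌ conjugate base + acid, settled at all times (K = 3.20 × 10⁻⁹ M)
    substrate + acid → weak acid + acid + product (k = 31.0 /M/s)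
    substrate → weak acid + product (k = 5.80 × 10⁻⁵ /s)

In this flask the step with acid, taken by itself at the concentrations as charged, has a half-life of substrate of 7.5 min, shorter than the 200 min of the step without acid, and just after the start it uses substrate 27 times as fast. At 12.0 min this flask holds substrate at 30.5%, weak acid at 0.0347 M and acid at 104% of its charge.

(All runs were generated by integration with made-up constants; the scatter is artificial.)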